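**Retrosynthetic overview**
1. Target 15 ⇐ all-cis tetralin diester 14 (LiAlH4) ⇐ 1-aryl-1,4-dihydronaphthalene diester 13 by syn hydrogenation anti to the aryl group; this sets C6 and C7 of the target from C8.
2. 13 ⇐ spiro[4.5]trienone 12 by an acid-induced dienone–phenol ring expansion: the benzylic spiro-ring carbon shifts 1,2 to the ring carbon para to OMe, turning the spiro five-membered ring into fused ring B.
3. 12 ⇐ vinyl iodide 11 (Pd carbonylation) ⇐ quinone methide 8 + ynoate 9 + iodide, by an enantioselective 1,6-addition/para-alkylation (3+2) spiroannulation that sets the only pre-existing stereocentre.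
4. 8 ⇐ symmetric carbinol 6 (dehydration, then mono-pivaloylation at the quinone methide stage) ⇐ 4-bromoguaiacol 3 + ethyl formate ⇐ catechol.
5. Ring order: the two aryl rings (from catechol) → spirocyclopentene (step 5) → ring B by ring expansion (step 7).

Assumption: the target is made exactly as drawn, which is the all-cis (6R,7S,8S) isomer (aryl and both CH2OH groups on one face); ethyl formate and methyl 4-chlorobut-2-ynoate are bought.

**Step 1**
Reactants: 1 catechol
Product: 2 2-methoxyphenol (guaiacol)
Conditions: MeI (0.95 equiv), K2CO3 (1.0 equiv), acetone, 56 °C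
Reagents that add atoms: iodomethane, CI
Why: Williamson mono-O-methylation of one of two equivalent phenols; veratrole and unreacted catechol are removed by base extraction and distillation.

**Step 2**
Reactants: 2 2-methoxyphenol
Product: 3 4-bromo-2-methoxyphenol
Conditions: NBS (1.0 equiv), MeCN, −10 → 23 °C
Reagents that add atoms: N-bromosuccinimide, O=C1CCC(=O)N1Br
Why: electrophilic aromatic bromination goes para to the free OH, the stronger director.

**Step 3**
Reactants: 3 4-bromo-2-methoxyphenol (2 equiv); 4 ethyl formate
Product: 6 bis(4-hydroxy-3-methoxyphenyl)methanol, via lithium 4-lithio-2-methoxyphenolate 5 (not isolated)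
Conditions: n-BuLi (2.1 equiv per 3), THF, −78 → −20 °C; HCO2Et (0.48 equiv), −78 → 23 °C; AcOH quench
Reagents that add atoms: none
Why: O-deprotonation then bromine–lithium exchange gives dianion 5, which adds twice to the formate ester (ester → aldehyde → secondary alkoxide), a standard symmetric benzhydrol synthesis that fixes both aryl–carbon bonds para to OH.

**Step 4**
Reactants: 6 bis(4-hydroxy-3-methoxyphenyl)methanol
Product: 8 4-[(3-methoxy-4-oxocyclohexa-2,5-dien-1-ylidene)methyl]-2-methoxyphenyl 2,2-dimethylpropanoate (quinone methide pivalate), via hydroxy quinone methide 7 (not isolated)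
Conditions: CSA (5 mol %), 4 Å MS, CH2Cl2/THF, 23 °C; then i-Pr2NEt (2.2 equiv), PivCl (1.05 equiv), −40 → 0 °C; cold aq. NaHCO3 wash; solution used at once
Reagents that add atoms: pivaloyl chloride, CC(C)(C)C(Cl)=O
Why: acid-catalysed dehydration of the doubly para-hydroxylated benzhydrol gives quinone methide 7, which has a single OH (its two oxygens are equivalent by tautomerism), so O-acylation of its ammonium salt can only give the mono-pivalate 8; this differentiates the two aryl rings without statistics and caps the future pendant phenol against later retro-1,6 chemistry.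

**Step 5**
Reactants: 8 quinone methide pivalate; 9 methyl 4-chlorobut-2-ynoate
Product: 11 methyl (1S)-3-iodo-7-methoxy-1-[3-methoxy-4-(2,2-dimethylpropanoyloxy)phenyl]-8-oxospiro[4.5]deca-2,6,9-triene-2-carboxylate (both C5 epimers), via iodoalkene phenolate adduct 10 (not isolated)
Conditions: 9 (1.3 equiv), NaI (1.5 equiv, ground), chiral urea–ammonium iodide Q*I = N-(9-anthracenylmethyl)-9-deoxy-9-[3-(3,5-bis(trifluoromethyl)phenyl)ureido]-epi-quininium iodide (10 mol %), 4 Å MS, PhMe/CH2Cl2 4:1, −30 → 0 °C, dark
Reagents that add atoms: sodium iodide, [Na+].[I-]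
Why: Proposed new method: iodide, carried into solution as its ion pair with the chiral ammonium cation, adds reversibly to C3 of ynoate 9 (β to the ester) to give a 3-iodoallenolate held by the urea N–H bonds; this allenolate attacks through C2 the exocyclic carbon of quinone methide 8, whose carbonyl oxygen sits in the same chiral pocket, so one face of the methide is chosen and the benzylic stereocentre (C1 of 11, later C8 of the target) is set as S (the quinidine-derived pseudo-enantiomer of the catalyst is used if assay shows the opposite sense); the ammonium aryloxide 10 then attacks CH2Cl through its para (ipso) carbon in a 5-exo-tet Winstein Ar1−-5 alkylation that dearomatises ring A, closes the spirocyclopentene with the alkene already between C2 and C3, and releases chloride, which solid NaI exchanges for iodide to turn the catalyst over; only the (Z)-iodoalkene has CH2Cl cis to the new C–C bond, and the (E) isomer can equilibrate by iodide addition–elimination; the closest known reaction types are the iodide/Lewis-acid β-iodo Morita–Baylis–Hillman (halo-aldol) coupling of ynoates with aldehydes, chiral ammonium ion-pair 1,6-additions to para-quinone methides, and base-mediated 1,6-addition/dearomative alkylation spiroannulations of tert-butyl-substituted quinone methides, none of which uses a quinone methide as the halo-allenolate acceptor, an unhindered guaiacyl quinone methide, or gives a spiro[4.5]trienone enantioselectively.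

**Step 6**
Reactants: 11 spiro vinyl iodide
Product: 12 dimethyl (1S)-7-methoxy-1-[3-methoxy-4-(2,2-dimethylpropanoyloxy)phenyl]-8-oxospiro[4.5]deca-2,6,9-triene-2,3-dicarboxylate (both C5 epimers)
Conditions: Pd(OAc)2 (5 mol %), Xantphos (6 mol %), CO (1 atm), MeOH (10 equiv), Et3N (2 equiv), DMF, 50 °C
Reagents that add atoms: carbon monoxide, [C-]#[O+]; methanol, CO
Why: palladium-catalysed alkoxycarbonylation of a β-iodoenoate (oxidative addition, CO insertion, methanolysis) installs the second ester on the ring alkene without touching the stereocentre.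

**Step 7**
Reactants: 12 spiro diester
Product: 13 dimethyl (1S)-7-hydroxy-6-methoxy-1-[3-methoxy-4-(2,2-dimethylpropanoyloxy)phenyl]-1,4-dihydronaphthalene-2,3-dicarboxylate
Conditions: CF3CO2H (10 equiv), CH2Cl2, −20 → 0 °C, argon
Reagents that add atoms: none
Why: dienone–phenol rearrangement: O-protonation turns the cross-conjugated dienone into a hydroxyarenium ion, the better-migrating spiro-ring carbon (secondary, benzylic C1 rather than the CH2) shifts 1,2 with retention to the ring carbon para to OMe (C10, the less hindered terminus giving the OMe-stabilised arenium ion), and loss of H+ re-aromatises ring A, so the spiro five-membered ring expands to fused ring B; both spiro epimers converge, and the pivaloyloxyaryl group and ester-bearing alkene disfavour ionisation of C1, so its configuration is kept.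

**Step 8**
Reactants: 13 dihydronaphthalene diester
Product: 14 dimethyl (1S,2S,3R)-7-hydroxy-6-methoxy-1-[3-methoxy-4-(2,2-dimethylpropanoyloxy)phenyl]-1,2,3,4-tetrahydronaphthalene-2,3-dicarboxylate
Conditions: H2 (20 bar), 10% Pd/C, EtOAc, 23 °C
Reagents that add atoms: none
Why: heterogeneous syn hydrogenation of the tetrasubstituted C2=C3 bond from the face opposite the pseudo-axial C1 aryl group puts both esters cis to the aryl group, setting C2 (S) and C3 (R) in the all-cis arrangement.

**Step 9**
Reactants: 14 tetralin diester
Product: 15 (6R,7S,8S)-8-(4-hydroxy-3-methoxyphenyl)-6,7-bis(hydroxymethyl)-3-methoxy-5,6,7,8-tetrahydronaphthalen-2-ol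
Conditions: LiAlH4 (6 equiv), THF, 0 → 23 °C; aqueous work-up at pH 5
Reagents that add atoms: none
Why: hydride reduction converts both esters to primary alcohols and cleaves the aryl pivalate to the phenol faster than any enolisation, so no stereocentre is touched.

**Compound list**
1 | catechol | Oc1ccccc1O | starting material
2 | 2-methoxyphenol | COc1ccccc1O | intermediate
3 | 4-bromo-2-methoxyphenol | COc1cc(Br)ccc1O | intermediate
4 | ethyl formate | CCOC=O | starting material
5 | lithium 4-lithio-2-methoxyphenolate | [Li]c1ccc([O-])c(OC)c1.[Li+] | intermediate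
6 | bis(4-hydroxy-3-methoxyphenyl)methanol | COc1cc(ccc1O)C(O)c1ccc(O)c(OC)c1 | intermediate
7 | 4-[(4-hydroxy-3-methoxyphenyl)methylidene]-2-methoxycyclohexa-2,5-dien-1-one (E/Z not defined) | COC1=CC(=Cc2ccc(O)c(OC)c2)C=CC1=O | intermediate
8 | 4-[(3-methoxy-4-oxocyclohexa-2,5-dien-1-ylidene)methyl]-2-methoxyphenyl 2,2-dimethylpropanoate (E/Z not defined) | COC1=CC(=Cc2ccc(OC(=O)C(C)(C)C)c(OC)c2)C=CC1=O | intermediate
9 | methyl 4-chlorobut-2-ynoate | COC(=O)C#CCCl | starting material
10 | methyl (2Z)-4-chloro-2-[(R)-(4-hydroxy-3-methoxyphenyl)[3-methoxy-4-(2,2-dimethylpropanoyloxy)phenyl]methyl]-3-iodobut-2-enoate (present as its ammonium phenolate) | COC(=O)/C(=C(\I)CCl)[C@H](c1ccc(O)c(OC)c1)c1ccc(OC(=O)C(C)(C)C)c(OC)c1 | intermediate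
11 | methyl (1S)-3-iodo-7-methoxy-1-[3-methoxy-4-(2,2-dimethylpropanoyloxy)phenyl]-8-oxospiro[4.5]deca-2,6,9-triene-2-carboxylate (spiro C5 not defined) | COC(=O)C1=C(I)CC2(C=CC(=O)C(OC)=C2)[C@@H]1c1ccc(OC(=O)C(C)(C)C)c(OC)c1 | intermediate
12 | dimethyl (1S)-7-methoxy-1-[3-methoxy-4-(2,2-dimethylpropanoyloxy)phenyl]-8-oxospiro[4.5]deca-2,6,9-triene-2,3-dicarboxylate (spiro C5 not defined) | COC(=O)C1=C(C(=O)OC)CC2(C=CC(=O)C(OC)=C2)[C@@H]1c1ccc(OC(=O)C(C)(C)C)c(OC)c1 | intermediate
13 | dimethyl (1S)-7-hydroxy-6-methoxy-1-[3-methoxy-4-(2,2-dimethylpropanoyloxy)phenyl]-1,4-dihydronaphthalene-2,3-dicarboxylate | COC(=O)C1=C(C(=O)OC)Cc2cc(OC)c(O)cc2[C@@H]1c1ccc(OC(=O)C(C)(C)C)c(OC)c1 | intermediate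
14 | dimethyl (1S,2S,3R)-7-hydroxy-6-methoxy-1-[3-methoxy-4-(2,2-dimethylpropanoyloxy)phenyl]-1,2,3,4-tetrahydronaphthalene-2,3-dicarboxylate | COc1cc([C@H]2c3cc(O)c(OC)cc3C[C@@H](C(=O)OC)[C@H]2C(=O)OC)ccc1OC(=O)C(C)(C)C | intermediate
15 | (6R,7S,8S)-8-(4-hydroxy-3-methoxyphenyl)-6,7-bis(hydroxymethyl)-3-methoxy-5,6,7,8-tetrahydronaphthalen-2-ol | COc1cc([C@H]2c3cc(O)c(OC)cc3C[C@@H](CO)[C@H]2CO)ccc1O | target

**Step count and risks**
Total: 9 steps. Longest linear sequence: 9 steps (1 → 15); 4 and 9 enter as purchased materials.

The three steps most likely to fail are step 5, step 7 and step 8.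

Step 5 (the proposed new spiroannulation) may fail because iodide does not add to the ynoate without a Lewis acid, because the ee is low on an unhindered quinone methide used as an E/Z mixture, or because the aryloxide is O-alkylated intermolecularly. The fallback uses only known reaction types, sets out from 8 and comes back at 12. A copper-acetylide 1,6-addition of tert-butyldimethyl(prop-2-yn-1-yloxy)silane to the quinone methide (CuI, i-Pr2NEt, PhMe; with Ph-pybox of the required handedness on the copper if the asymmetric variant carries over, otherwise racemic) gives the diarylbutynyl silyl ether F1. Oxidative syn bis(methoxycarbonylation) of the alkyne (PdI2/KI cat., CO/air, MeOH) gives the (Z)-maleate diester F2, in which the CH2O arm is cis to the diarylmethyl group. PPh3Br2 in CH2Cl2 converts the silyl ether directly into the allylic bromide F3. K2CO3 in MeCN at 0 °C then effects the classical phenoxide para-alkylation (Winstein Ar1−-5) to give 12, bypassing 11 and step 6. If F1 was made racemic, 13 (one stereocentre) is resolved by preparative chiral SFC after step 7.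

Step 7 (ring expansion) may fail by migration of the CH2 carbon, by migration to the carbon ortho to OMe, or by partial ionisation of C1 with loss of ee. The fallback replaces the concerted shift by a stepwise fragmentation–Friedel–Crafts ring expansion; it sets out from 12 and comes back at 15. K2CO3 in MeOH removes the pivalate, and the freed pendant phenoxide cleaves the C1–C5 bond (retro-1,6-addition) to give the ring-opened quinone methide F4, in which only the former C1 can re-bond to ring A. CF3CO2H (or the chiral phosphoric acid TRIP, as the enantiomer giving the (1S) product, for an enantioselective closure) then closes ring B para to OMe, as in classical cyclolignan formation, to give the des-pivaloyl dihydronaphthalene F5, which is resolved by chiral SFC if needed. Hydrogenation as in step 8 gives the diphenol tetralin diester F6, and LiAlH4 gives 15.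

Step 8 (hydrogenation) may fail by palladium-surface dehydrogenation of the 1,4-dihydronaphthalene to the arylnaphthalene, by alkene migration toward C1, or by slow reduction of the tetrasubstituted alkene. The fallback sets out from 13 and comes back at 15. i-Bu2AlH (CH2Cl2, −78 → 0 °C) reduces both esters and removes the pivalate to give the dienyl tetraol F7. Hydroxyl-directed homogeneous hydrogenation with [Ir(cod)(PCy3)(py)]PF6 (H2, CH2Cl2, 23 °C) then adds hydrogen on the face away from the aryl group and gives 15 directly.

**Further compounds**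
F1 | step 5 | 4-[(1R)-4-(tert-butyldimethylsilyloxy)-1-(4-hydroxy-3-methoxyphenyl)but-2-yn-1-yl]-2-methoxyphenyl 2,2-dimethylpropanoate | CC(C)(C)[Si](C)(C)OCC#C[C@H](c1ccc(O)c(OC)c1)c1ccc(OC(=O)C(C)(C)C)c(OC)c1
F2 | step 5 | dimethyl (2Z)-2-[(tert-butyldimethylsilyloxy)methyl]-3-[(R)-(4-hydroxy-3-methoxyphenyl)[3-methoxy-4-(2,2-dimethylpropanoyloxy)phenyl]methyl]but-2-enedioate | COC(=O)/C(=C(/CO[Si](C)(C)C(C)(C)C)C(=O)OC)[C@H](c1ccc(O)c(OC)c1)c1ccc(OC(=O)C(C)(C)C)c(OC)c1
F3 | step 5 | dimethyl (2E)-2-(bromomethyl)-3-[(R)-(4-hydroxy-3-methoxyphenyl)[3-methoxy-4-(2,2-dimethylpropanoyloxy)phenyl]methyl]but-2-enedioate | COC(=O)/C(=C(/CBr)C(=O)OC)[C@H](c1ccc(O)c(OC)c1)c1ccc(OC(=O)C(C)(C)C)c(OC)c1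
F4 | step 7 | dimethyl (2Z)-2-[(4-hydroxy-3-methoxyphenyl)methyl]-3-[(3-methoxy-4-oxocyclohexa-2,5-dien-1-ylidene)methyl]but-2-enedioate | COC(=O)/C(Cc1ccc(O)c(OC)c1)=C(/C=C1C=CC(=O)C(OC)=C1)C(=O)OC
F5 | step 7 | dimethyl (1S)-7-hydroxy-1-(4-hydroxy-3-methoxyphenyl)-6-methoxy-1,4-dihydronaphthalene-2,3-dicarboxylate | COC(=O)C1=C(C(=O)OC)Cc2cc(OC)c(O)cc2[C@@H]1c1ccc(O)c(OC)c1
F6 | step 7 | dimethyl (1S,2S,3R)-7-hydroxy-1-(4-hydroxy-3-methoxyphenyl)-6-methoxy-1,2,3,4-tetrahydronaphthalene-2,3-dicarboxylate | COc1cc([C@H]2c3cc(O)c(OC)cc3C[C@@H](C(=O)OC)[C@H]2C(=O)OC)ccc1O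
F7 | step 8 | (8S)-8-(4-hydroxy-3-methoxyphenyl)-6,7-bis(hydroxymethyl)-3-methoxy-5,8-dihydronaphthalen-2-ol | COc1cc([C@H]2c3cc(O)c(OC)cc3CC(CO)=C2CO)ccc1O
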